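## The problem

Talarominine A (15) is a 2,3,4,6-tetrasubstituted benzofuran. Ring A is the carbocycle C3a–C4–C5–C6–C7–C7a (an orcinol unit with C4-methyl and C6-OH), ring B is the furan O1–C2–C3–C3a–C7a, and ring C is the 3,5-dihydroxy-2,4-dimethylphenyl group on C3. The hardest point is C3. Its bond to C1' lies between the C2 side chain, the peri C4-methyl group and the C2'-methyl group, so any sp2–sp2 coupling there is a threefold ortho-hindered biaryl synthesis. The second problem is regiochemistry in ring A. C3a must be the orcinol carbon between oxygen and methyl, yet closures onto an orcinol ether can equally use the carbon between the two oxygen atoms, and the peri strain of the wanted isomer pushes them there. The third problem is ring C, which is joined through the carbon meta to both hydroxy groups, a position that electrophilic substitution of a resorcinol does not reach. There is no stereocentre, and only the C3–C1' axis could carry stereochemical information. The end game is limited by three electron-rich phenols, the benzofuran and an aliphatic methyl ester that tolerates neither hydroxide nor organometallic reagents. The enabling feature is the string C2–CH2–CH2–C(=O)OMe. It is four carbon atoms with oxygen on both termini (O1 on C2, O and OMe on the ester carbon), which is a 2-methoxyfuran in ring-opened form. It hangs on C3, which is doubly benzylic and ortho to the C7a oxygen, so the skeleton of 15 is an isomer of a (2-hydroxyaryl)(aryl)(5-methoxyfuran-2-yl)methane.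

## Retrosynthesis

**15 ⇒ 14.** Only the two O–CH3 bonds at C3' and C5' of ring C are cut. These oxygen atoms stay methyl ethers because commercial aldehyde 1 already carries them and because they must survive n-BuLi twice and the acid of the key step. The ring A oxygen atoms carry MOM groups, which fall off inside the key step. The skeleton does not get simpler here. The forward reaction must cleave two flanked aryl methyl ethers without losing the aliphatic methyl ester.

**14 ⇒ 10 + 11 (through 13 and 12).** The bonds C2–C3 and C2–O1 are cut, and the ester carbonyl oxygen is joined back to C2.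

- C2, the CH2CH2 link and the CO2Me group collapse into commercial 2-methoxyfuran 11, and C3 is left as the carbinol carbon of diarylmethanol 10.
- Among the neighbouring cuts, C3–C1' leaves the hindered biaryl coupling, C3–C3a at the benzofuran stage reopens the ring A regiochemistry, and C2–CH2 makes no use of the ester.
- The chosen cut removes ring B, the whole side chain and the ester in one operation and leaves a plain benzhydrol.
- The forward reaction must alkylate 11 at its free alpha-carbon (12), open the furan to keto ester 13, shed two MOM groups, and close and aromatise ring B, all in one flask.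

**10 ⇒ 9 (from 8) + 5.** The C3–C3a bond is cut.

- Of the two aryl–C3 bonds this one is chosen because ring A is easily functionalised at exactly this carbon (bromide 8).
- C1' of ring C is meta to both oxygen atoms and is best bought with its carbon substituent in place (aldehyde 5).
- Both fragments are simple benzenes.
- The forward reaction is the addition of a di-ortho-substituted aryllithium 9 to a non-enolisable aldehyde, so the crowded carbon is built as sp3 and not by coupling two sp2 centres.

**8 ⇒ 7 ⇒ 6.** The C–Br bond and the two O–CH2OMe bonds are cut, which leads to orcinol 6. Bromination of the diether 7 must take the carbon between OMOM and methyl (para to the other OMOM) and not the carbon between the two OMOM groups. This fixes the ring A regiochemistry before any ring is closed.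

**5 ⇒ 1.** The C2'–CH3 bond is cut. Aldehyde 1 is symmetric, so its two ortho carbons are equivalent, and each lies between the formyl carbon and a methoxy group. One directed lithiation and methylation on the masked aldehyde (2, 3, 4) is all the forward step needs.

## Roads not taken

Alternative 1: cut C3–C1' (the most obvious plan).

- Forward key step: Suzuki–Miyaura coupling of methyl 3-(3-iodo-6-methoxy-4-methyl-1-benzofuran-2-yl)propanoate A1 with (3,5-dimethoxy-2,4-dimethylphenyl)boronic acid A2. A1 would come from iodocyclisation of methyl 5-(2,4-dimethoxy-6-methylphenyl)pent-4-ynoate A3, itself a Sonogashira product.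
- The coupling must form an sp2–sp2 bond flanked by the C2 chain, the peri C4-methyl and the C2'-methyl group. Transmetalation and reductive elimination are therefore slow, and protodeboronation of electron-rich A2 and reduction of A1 compete.
- A2 needs boron on the ring C carbon meta to both oxygen atoms, which costs extra steps.
- The side chain is carried in separately and its ester plays no constructive role.
- The chosen plan makes both bonds to C3 at a tetrahedral or cationic carbon and is shorter.

Alternative 2: cut C3–C3a in an aryl ether.

- Forward key step: acid cyclodehydration of methyl 5-(3,5-dimethoxy-2,4-dimethylphenyl)-4-(3-methoxy-5-methylphenoxy)-5-oxopentanoate A4.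
- The ring can close at either ortho carbon of the aryloxy group. The wanted closure next to the methyl group builds up the peri strain in its transition state, while closure between the two oxygen atoms does not.
- The ortho-methylated aryl ketone is twisted and poorly electrophilic, and strong acids are known to move aryl groups from C3 to C2 in such systems.
- In the chosen plan the regiochemistry is settled in bromide 8, and the ring closure forms a C–O bond that has no regiochemical choice.

Alternative 3: read C3, C2, the two CH2 groups and the ester carbon as a ring-opened cyclopentane-1,3-dione.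

- Forward key step: methoxide retro-Claisen opening and cyclodehydration of 2-(3,5-dimethoxy-2,4-dimethylphenyl)-2-(2-hydroxy-4-methoxy-6-methylphenyl)cyclopentane-1,3-dione A5. A5 would be made by electrophilic arylation of 2-(3,5-dimethoxy-2,4-dimethylphenyl)cyclopentane-1,3-dione A6 at its C2.
- The fragmentation is attractive, but A5 holds a quaternary carbon with two ortho-substituted aryl groups and is more crowded than anything in the target.
- Its formation needs a stoichiometric tetravalent lead or iodonium aryl donor derived from ring A.
- The precursor of the key step would be as complex as its product.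
- The chosen plan uses the same latent 1,4-dioxygenation but joins the pieces at a secondary cation.

Key step: step 5

Assumption: the SMILES gives no axial descriptor, so the C3–C1' axis is treated as configurationally undefined and 15 is made without control of this axis.

## Steps

Step 1
Reactants: 1 3,5-dimethoxy-4-methylbenzaldehyde
Product: 5 3,5-dimethoxy-2,4-dimethylbenzaldehyde, via amino alkoxide 2 (not isolated), via ring-lithiated amino alkoxide 3 (not isolated), via methylated amino alkoxide 4 (not isolated)
Conditions: Me2NCH2CH2N(Me)Li (from the amine and n-BuLi), THF, −20 °C; n-BuLi, −20 °C; MeI, −78 °C → rt; then H2O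
Reagents that add atoms: iodomethane, SMILES: CI
Why: Alpha-amino alkoxide-directed ortho-lithiation: the lithium amide masks the aldehyde as 2, whose chelating diamine arm and the neighbouring methoxy group together direct n-BuLi to the carbon between them (the two such carbons are equivalent by symmetry) to give 3. MeI gives 4, and water releases aldehyde 5 in the same flask.

Step 2
Reactants: 6 orcinol (5-methylbenzene-1,3-diol)
Product: 7 1,3-bis(methoxymethoxy)-5-methylbenzene
Conditions: MOMCl, i-Pr2NEt, CH2Cl2, 0 °C → rt
Reagents that add atoms: chloromethyl methyl ether, SMILES: COCCl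
Why: Routine O-alkylation of both phenols. MOM survives NBS and n-BuLi, stabilises aryllithium 9 by chelation and is lost under the acid of the key step.

Step 3
Reactants: 7 1,3-bis(methoxymethoxy)-5-methylbenzene
Product: 8 2-bromo-1,5-bis(methoxymethoxy)-3-methylbenzene
Conditions: NBS (1 equiv), MeCN, 0 °C, dark
Reagents that add atoms: N-bromosuccinimide, SMILES: O=C1CCC(=O)N1Br
Why: Electrophilic aromatic bromination; orcinol diethers are known to react at the carbon para to one alkoxy group and next to the methyl group, because the carbon between the two alkoxy groups is shielded. One equivalent at low temperature should prevent a second bromination.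

Step 4
Reactants: 8 2-bromo-1,5-bis(methoxymethoxy)-3-methylbenzene; 5 3,5-dimethoxy-2,4-dimethylbenzaldehyde
Product: 10 [2,4-bis(methoxymethoxy)-6-methylphenyl](3,5-dimethoxy-2,4-dimethylphenyl)methanol (racemic), via aryllithium 9 (not isolated)
Conditions: n-BuLi, THF, −78 °C; then 5, −78 → 0 °C; then H2O
Reagents that add atoms: none
Why: Bromine–lithium exchange and 1,2-addition of an aryllithium to a non-enolisable benzaldehyde; the crowded C3–C3a bond forms at a trigonal carbon that becomes tetrahedral, which asks far less than an sp2–sp2 coupling. The carbinol centre is racemic and is erased in step 5.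

Step 5
Reactants: 10 [2,4-bis(methoxymethoxy)-6-methylphenyl](3,5-dimethoxy-2,4-dimethylphenyl)methanol; 11 2-methoxyfuran
Product: 14 methyl 3-[3-(3,5-dimethoxy-2,4-dimethylphenyl)-6-hydroxy-4-methyl-1-benzofuran-2-yl]propanoate, via methoxyfuran adduct 12 (not isolated), via keto ester 13 (not isolated)
Conditions: 11 (2.5 equiv), Sc(OTf)3 (5 mol %), 4 Å MS, CH2Cl2, −20 → 0 °C; then HCl in MeOH (1.25 M), rt → 40 °C, same flask
Reagents that add atoms: none
Why: Proposed new method: the closest known reaction type is the acid-induced furan ring-opening/benzofuran ring-closure of (2-hydroxyaryl)(5-alkylfuran-2-yl)methanes (Butin reaction), which ends in a 3-oxoalkyl chain on C2, whereas a 5-alkoxyfuran, which should end in an ester, has not been put through it. Sc(OTf)3 ionises 10 to a benzhydryl cation stabilised by the ortho and para oxygen atoms of ring A, and 11 should attack it through its free alpha-carbon (Friedel–Crafts alkylation, the mode known for acid-catalysed additions of 11 to imines and nitroalkenes), which makes the C3–C2 bond at an sp3 centre and gives 12. In methanolic HCl the ketene-acetal-like furan of 12 is protonated at both beta-carbons and opened by methanol or a trace of water, so that the substituted furan carbon becomes the C2 ketone, the two CH groups the CH2CH2 link and the C(OMe) carbon the methyl ester; this should be faster than MOM loss, so the phenol stays masked while the reversible ipso-protonation of the furan is drained. Loss of both MOM groups as dimethoxymethane gives 13, whose C7a-OH adds to the C2 carbonyl or its oxocarbenium form in a 5-exo-trig closure of ring B, and loss of water across C2–C3 aromatises the ring, the irreversible sink of all preceding equilibria. No stereocentre survives, since the C3 centre of 10, 12 and 13 becomes sp2. Three selectivities are needed: attack at furan C5 rather than C3 is secured by the methoxy group, which polarises the ring toward C5 and blocks C2; closure by the C7a-OH rather than the C6-OH is secured by ring size, as only the former reaches C2; and the ring A regiochemistry is already locked in the C3–C3a bond of 10, so the peri C4-methyl group cannot divert the closure.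

Step 6
Reactants: 14 methyl 3-[3-(3,5-dimethoxy-2,4-dimethylphenyl)-6-hydroxy-4-methyl-1-benzofuran-2-yl]propanoate
Product: 15 talarominine A, methyl 3-[3-(3,5-dihydroxy-2,4-dimethylphenyl)-6-hydroxy-4-methyl-1-benzofuran-2-yl]propanoate
Conditions: BBr3, CH2Cl2, −78 °C → rt; then MeOH, 0 °C → reflux
Reagents that add atoms: none
Why: Aryl methyl ether cleavage with BBr3; both ring C methoxy groups are flanked by methyl groups, twisted out of conjugation and therefore basic, so they should cleave under mild conditions. The methanol quench converts the boron species into B(OMe)3 and HBr, and brief heating re-esterifies any acid formed by partial ester cleavage (Fischer esterification).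

## Compound list

1 | 3,5-dimethoxy-4-methylbenzaldehyde | COc1cc(C=O)cc(OC)c1C | starting material
2 | lithium (3,5-dimethoxy-4-methylphenyl){[2-(dimethylamino)ethyl](methyl)amino}methanolate (racemic) | [Li]OC(N(C)CCN(C)C)c1cc(OC)c(C)c(OC)c1 | intermediate
3 | lithium {[2-(dimethylamino)ethyl](methyl)amino}(2-lithio-3,5-dimethoxy-4-methylphenyl)methanolate (racemic) | [Li]OC(N(C)CCN(C)C)c1cc(OC)c(C)c(OC)c1[Li] | intermediate
4 | lithium (3,5-dimethoxy-2,4-dimethylphenyl){[2-(dimethylamino)ethyl](methyl)amino}methanolate (racemic) | [Li]OC(N(C)CCN(C)C)c1cc(OC)c(C)c(OC)c1C | intermediate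
5 | 3,5-dimethoxy-2,4-dimethylbenzaldehyde | O=Cc1cc(OC)c(C)c(OC)c1C | intermediate
6 | orcinol (5-methylbenzene-1,3-diol) | Cc1cc(O)cc(O)c1 | starting material
7 | 1,3-bis(methoxymethoxy)-5-methylbenzene | COCOc1cc(C)cc(OCOC)c1 | intermediate
8 | 2-bromo-1,5-bis(methoxymethoxy)-3-methylbenzene | Brc1c(C)cc(OCOC)cc1OCOC | intermediate
9 | [2,4-bis(methoxymethoxy)-6-methylphenyl]lithium | [Li]c1c(C)cc(OCOC)cc1OCOC | intermediate
10 | [2,4-bis(methoxymethoxy)-6-methylphenyl](3,5-dimethoxy-2,4-dimethylphenyl)methanol (racemic) | COCOc1cc(C)c(C(O)c2cc(OC)c(C)c(OC)c2C)c(OCOC)c1 | intermediate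
11 | 2-methoxyfuran | COc1ccco1 | starting material
12 | 2-{[2,4-bis(methoxymethoxy)-6-methylphenyl](3,5-dimethoxy-2,4-dimethylphenyl)methyl}-5-methoxyfuran (racemic) | COCOc1cc(C)c(C(c2ccc(OC)o2)c2cc(OC)c(C)c(OC)c2C)c(OCOC)c1 | intermediate
13 | methyl 5-(2,4-dihydroxy-6-methylphenyl)-5-(3,5-dimethoxy-2,4-dimethylphenyl)-4-oxopentanoate (racemic) | COC(=O)CCC(=O)C(c1c(C)cc(O)cc1O)c1cc(OC)c(C)c(OC)c1C | intermediate
14 | methyl 3-[3-(3,5-dimethoxy-2,4-dimethylphenyl)-6-hydroxy-4-methyl-1-benzofuran-2-yl]propanoate | COC(=O)CCc1oc2cc(O)cc(C)c2c1-c1cc(OC)c(C)c(OC)c1C | intermediate
15 | talarominine A, methyl 3-[3-(3,5-dihydroxy-2,4-dimethylphenyl)-6-hydroxy-4-methyl-1-benzofuran-2-yl]propanoate | COC(=O)CCc1oc2cc(O)cc(C)c2c1-c1cc(O)c(C)c(O)c1C | target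

## Step count

Total steps: 6. Longest linear sequence: 5 steps (6 → 7 → 8 → 10 → 14 → 15, steps 2 to 6). Step 1 supplies the second fragment.

## Least certain steps

**Step 5 (key step, proposed new method).** Three processes are most likely to interfere.

- Acid-induced oligomerisation or solvolysis of 11 may occur before the crowded cation from 10 has been captured.
- In the second stage, ipso-protonation of the furan carbon that bears the benzhydryl group may be followed by loss of the stabilised benzhydryl cation (retro-Friedel–Crafts).
- The same ipso-protonation may instead let the double bond drift into conjugation with the carboxyl carbon. The freed phenol can then close a six-membered ring by oxa-Michael addition instead of the five-membered ring.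

These processes draw on the high basicity of the alkoxyfuran at the same carbon at which it is nucleophilic.

The fallback uses known chemistry, sets out from 10 and returns at 14. Oxidation of 10 with MnO2 gives [2,4-bis(methoxymethoxy)-6-methylphenyl](3,5-dimethoxy-2,4-dimethylphenyl)methanone F1. HCl in MeOH removes both MOM groups to give (2,4-dihydroxy-6-methylphenyl)(3,5-dimethoxy-2,4-dimethylphenyl)methanone F2. Double acylation with methyl 4-chloro-4-oxobutanoate, Et3N and DMAP gives the bis(methyl succinate) ester F3. Reductive keto ester cyclisation with low-valent titanium (TiCl3, Zn, DME, reflux; McMurry type) joins the ketone carbon (C3) to the carbonyl carbon of the ortho ester (C2) and gives the benzofuran 6-O-succinate F4. K2CO3 in MeOH then frees the C6-OH and reaches 14.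

**Step 6.** The aliphatic methyl ester may be cleaved along with the aryl ethers. The C5' ether, which is flanked on one side only, may be cleaved incompletely. The very electron-rich triphenol may also degrade under HBr during the quench.

The fallback sets out from 5 and returns at 15. The methyl ethers are exchanged before the fragments are joined. BBr3 on 5 gives 3,5-dihydroxy-2,4-dimethylbenzaldehyde F6, and MOMCl with i-Pr2NEt gives 3,5-bis(methoxymethoxy)-2,4-dimethylbenzaldehyde F7. Addition of 9 gives the tetra-MOM benzhydrol F8. The conditions of step 5 then lead through the tetra-MOM methoxyfuran adduct F9 and the fully free keto ester F10 directly to 15. The key step becomes the last step, and no boron halide meets the ester.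

**Step 1.** Ring lithiation may be slow or incomplete, because the C4-methyl group forces both methoxy groups to turn their methyl groups toward the ortho C–H bonds (buttressing). Lateral lithiation of the C4-methyl group may compete, and butyl addition is possible if masking of the aldehyde is incomplete.

The fallback sets out from 1 and returns at 5. NBS in MeCN brominates 1 at the carbon ortho to the formyl group and para to a methoxy group to give 2-bromo-3,5-dimethoxy-4-methylbenzaldehyde F5. Suzuki–Miyaura methylation with trimethylboroxine, Pd(PPh3)4 and K2CO3 in dioxane gives 5.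

## Further compounds

F1 | step 5 | [2,4-bis(methoxymethoxy)-6-methylphenyl](3,5-dimethoxy-2,4-dimethylphenyl)methanone | COCOc1cc(C)c(C(=O)c2cc(OC)c(C)c(OC)c2C)c(OCOC)c1
F2 | step 5 | (2,4-dihydroxy-6-methylphenyl)(3,5-dimethoxy-2,4-dimethylphenyl)methanone | Cc1cc(O)cc(O)c1C(=O)c1cc(OC)c(C)c(OC)c1C
F3 | step 5 | 4-(3,5-dimethoxy-2,4-dimethylbenzoyl)-5-methylbenzene-1,3-diyl bis(methyl succinate) | COC(=O)CCC(=O)Oc1cc(C)c(C(=O)c2cc(OC)c(C)c(OC)c2C)c(OC(=O)CCC(=O)OC)c1
F4 | step 5 | 3-(3,5-dimethoxy-2,4-dimethylphenyl)-2-(3-methoxy-3-oxopropyl)-4-methyl-1-benzofuran-6-yl methyl succinate | COC(=O)CCC(=O)Oc1cc(C)c2c(-c3cc(OC)c(C)c(OC)c3C)c(CCC(=O)OC)oc2c1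
F5 | step 1 | 2-bromo-3,5-dimethoxy-4-methylbenzaldehyde | O=Cc1cc(OC)c(C)c(OC)c1Br
F6 | step 6 | 3,5-dihydroxy-2,4-dimethylbenzaldehyde | O=Cc1cc(O)c(C)c(O)c1C
F7 | step 6 | 3,5-bis(methoxymethoxy)-2,4-dimethylbenzaldehyde | O=Cc1cc(OCOC)c(C)c(OCOC)c1C
F8 | step 6 | [2,4-bis(methoxymethoxy)-6-methylphenyl][3,5-bis(methoxymethoxy)-2,4-dimethylphenyl]methanol (racemic) | COCOc1cc(C)c(C(O)c2cc(OCOC)c(C)c(OCOC)c2C)c(OCOC)c1
F9 | step 6 | 2-{[2,4-bis(methoxymethoxy)-6-methylphenyl][3,5-bis(methoxymethoxy)-2,4-dimethylphenyl]methyl}-5-methoxyfuran (racemic) | COCOc1cc(C)c(C(c2ccc(OC)o2)c2cc(OCOC)c(C)c(OCOC)c2C)c(OCOC)c1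
F10 | step 6 | methyl 5-(2,4-dihydroxy-6-methylphenyl)-5-(3,5-dihydroxy-2,4-dimethylphenyl)-4-oxopentanoate (racemic) | COC(=O)CCC(=O)C(c1c(C)cc(O)cc1O)c1cc(O)c(C)c(O)c1C
A1 | alternative 1 | methyl 3-(3-iodo-6-methoxy-4-methyl-1-benzofuran-2-yl)propanoate | COC(=O)CCc1oc2cc(OC)cc(C)c2c1I
A2 | alternative 1 | (3,5-dimethoxy-2,4-dimethylphenyl)boronic acid | COc1cc(B(O)O)c(C)c(OC)c1C
A3 | alternative 1 | methyl 5-(2,4-dimethoxy-6-methylphenyl)pent-4-ynoate | COC(=O)CCC#Cc1c(C)cc(OC)cc1OC
A4 | alternative 2 | methyl 5-(3,5-dimethoxy-2,4-dimethylphenyl)-4-(3-methoxy-5-methylphenoxy)-5-oxopentanoate (racemic) | COC(=O)CCC(Oc1cc(C)cc(OC)c1)C(=O)c1cc(OC)c(C)c(OC)c1C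
A5 | alternative 3 | 2-(3,5-dimethoxy-2,4-dimethylphenyl)-2-(2-hydroxy-4-methoxy-6-methylphenyl)cyclopentane-1,3-dione | COc1cc(C)c(C2(c3cc(OC)c(C)c(OC)c3C)C(=O)CCC2=O)c(O)c1
A6 | alternative 3 | 2-(3,5-dimethoxy-2,4-dimethylphenyl)cyclopentane-1,3-dione | COc1cc(C2C(=O)CCC2=O)c(C)c(OC)c1C
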